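Assumption: the target's single stereocentre (C-2 of the 2-methylbutanoyl group) is read from the SMILES as (R).

## Retrosynthetic overview

1. Target 27 → cut the pyrone C3–CH2 bond: Michael addition of 4-hydroxy-2-pyrone 6 to the o-quinone methide released from aryl Mannich base 25.
2. 25 → Mannich aminomethylation of prenylated acylphenol 24; 24 → C-prenylation of the symmetric 2,6-dihydroxy-4-methoxyphenyl ketone 22.
3. 22 → ortho-lithiation of bis-MOM 5-methoxyresorcinol 18 and acylation with (R)-Weinreb amide 16; the stereocentre comes from an Evans methylation (10 → 12).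
4. Pyrone 6 → lactonisation of diketo ester 5, made by crossed Claisen acylation of the dianion of methyl 3-oxopentanoate.
5. Ring order: the benzene ring is bought; the only ring built is the 2-pyrone (step 2), before the fragments are joined (step 12).

## Route

Step 1
Reactants: 1 methyl 3-oxopentanoate; 2 N-methoxy-N-methylpropanamide
Product: 5 methyl 4-methyl-3,5-dioxoheptanoate, via Na/Li dianion 3 (not isolated), via tetrahedral Weinreb adduct 4 (not isolated)
Conditions: NaH (1.1 eq), THF, 0 °C; n-BuLi (1.05 eq), 0 °C; 2 (0.9 eq), −78 → 0 °C; 1 M HCl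
Reagents that add atoms: none
Why: Crossed Claisen-type acylation of the Huckin–Weiler dianion at its more nucleophilic γ-carbon; the N,O-chelated adduct stops over-addition and proton transfer, and the new C4 centre is an enolised, racemic β-diketone carbon that becomes sp2 in step 2.

Step 2
Reactants: 5 methyl 4-methyl-3,5-dioxoheptanoate
Product: 6 6-ethyl-4-hydroxy-5-methyl-2H-pyran-2-one
Conditions: DBU (1.5 eq), PhMe, reflux; 1 M HCl
Reagents that add atoms: none
Why: Base-mediated lactonisation (enol oxygen of the C5 ketone onto the ester, loss of MeOH) gives the aromatic 4-hydroxy-2-pyrone.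

Step 3
Reactants: 7 (R)-4-benzyloxazolidin-2-one; 8 butanoyl chloride
Product: 10 (R)-4-benzyl-3-butanoyloxazolidin-2-one, via N-lithio oxazolidinone 9 (not isolated)
Conditions: n-BuLi (1.05 eq), THF, −78 °C; 8, −78 → 0 °C
Reagents that add atoms: none
Why: Standard N-acylation of the lithiated Evans auxiliary; the auxiliary stereocentre is not touched.

Step 4
Reactants: 10 (R)-4-benzyl-3-butanoyloxazolidin-2-one
Product: 12 (R)-4-benzyl-3-[(R)-2-methylbutanoyl]oxazolidin-2-one, via sodium Z-enolate 11 (not isolated)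
Conditions: NaHMDS (1.1 eq), THF, −78 °C; MeI (4 eq), −78 → −40 °C; chromatography
Reagents that add atoms: iodomethane, CI
Why: Evans asymmetric alkylation; the chelated Z-enolate is methylated on the face opposite the benzyl group, giving the (R)-centre (dr about 10:1, minor diastereomer removed by chromatography).

Step 5
Reactants: 12 (R)-4-benzyl-3-[(R)-2-methylbutanoyl]oxazolidin-2-one
Product: 14 (R)-2-methylbutanoic acid, via lithium peroxycarboxylate 13 (not isolated)
Conditions: LiOH·H2O, 30% H2O2, THF/H2O 3:1, 0 °C; aq. Na2SO3; HCl to pH 2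
Reagents that add atoms: hydrogen peroxide, OO
Why: LiOOH cleaves the exocyclic imide carbonyl selectively at 0 °C without epimerisation; sulfite reduces the peracid and the auxiliary is recovered.

Step 6
Reactants: 14 (R)-2-methylbutanoic acid
Product: 16 (R)-N-methoxy-N,2-dimethylbutanamide, via acyl imidazolide 15 (not isolated)
Conditions: CDI (1.1 eq), CH2Cl2, 0 °C → rt; MeNHOMe·HCl (1.2 eq), rt
Reagents that add atoms: N,O-dimethylhydroxylamine hydrochloride, CNOC.Cl
Why: CDI-mediated Weinreb amidation under near-neutral conditions, with no pathway to racemise the α-centre.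

Step 7
Reactants: 17 5-methoxybenzene-1,3-diol
Product: 18 1-methoxy-3,5-bis(methoxymethoxy)benzene
Conditions: MOMCl (2.5 eq), i-Pr2NEt (3 eq), CH2Cl2, 0 °C → rt
Reagents that add atoms: chloromethyl methyl ether, COCCl
Why: O-alkylation of both phenols gives MOM ethers that protect them and act as strong ortho-directing groups.

Step 8
Reactants: 18 1-methoxy-3,5-bis(methoxymethoxy)benzene; 16 (R)-N-methoxy-N,2-dimethylbutanamide
Product: 21 (R)-1-[4-methoxy-2,6-bis(methoxymethoxy)phenyl]-2-methylbutan-1-one, via aryllithium 19 (not isolated), via tetrahedral lithium adduct 20 (not isolated)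
Conditions: n-BuLi (1.1 eq), TMEDA (1.1 eq), THF, 0 °C, 1 h; 16, −78 → 0 °C; H2O
Reagents that add atoms: none
Why: Directed ortho-metalation at the carbon flanked by both OMOM groups, then Weinreb ketone synthesis; the stable chelate releases the ketone only on quench, so the α-stereocentre never meets base as a ketone.

Step 9
Reactants: 21 (R)-1-[4-methoxy-2,6-bis(methoxymethoxy)phenyl]-2-methylbutan-1-one
Product: 22 (R)-1-(2,6-dihydroxy-4-methoxyphenyl)-2-methylbutan-1-one
Conditions: conc. HCl (cat.), MeOH, rt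
Reagents that add atoms: none
Why: Acid-catalysed acetal methanolysis of the carbonyl-flanked MOM ethers is fast at rt, whereas acid enolisation of this hindered ketone with a tertiary α-H is far slower, so the stereocentre is kept.

Step 10
Reactants: 22 (R)-1-(2,6-dihydroxy-4-methoxyphenyl)-2-methylbutan-1-one; 23 1-bromo-3-methylbut-2-ene
Product: 24 (R)-1-[2,6-dihydroxy-4-methoxy-3-(3-methylbut-2-en-1-yl)phenyl]-2-methylbutan-1-one
Conditions: 10% aq. KOH (2.2 eq), 23 (1.0 eq), 0 °C → rt
Reagents that add atoms: none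
Why: C-alkylation of the phenoxide in water (solvated oxygen favours carbon attack); 22 is symmetric so only one mono-C-prenyl isomer can form, and the phenoxide-deactivated ketone does not enolise.

Step 11
Reactants: 24 (R)-1-[2,6-dihydroxy-4-methoxy-3-(3-methylbut-2-en-1-yl)phenyl]-2-methylbutan-1-one
Product: 25 (R)-1-{3-[(dimethylamino)methyl]-2,6-dihydroxy-4-methoxy-5-(3-methylbut-2-en-1-yl)phenyl}-2-methylbutan-1-one
Conditions: Me2N+=CH2 I− (1.1 eq), Et3N (1.1 eq), CH2Cl2, 0 °C → rt
Reagents that add atoms: N,N-dimethylmethylideneammonium iodide (Eschenmoser's salt), C=[N+](C)C.[I-]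
Why: Phenol Mannich reaction with a preformed iminium ion at the only free ring carbon, which is activated by two ortho and one para oxygen.

Step 12
Reactants: 25 (R)-1-{3-[(dimethylamino)methyl]-2,6-dihydroxy-4-methoxy-5-(3-methylbut-2-en-1-yl)phenyl}-2-methylbutan-1-one; 6 6-ethyl-4-hydroxy-5-methyl-2H-pyran-2-one
Product: 27 3-({2,4-dihydroxy-6-methoxy-3-[(2R)-2-methylbutanoyl]-5-(3-methylbut-2-en-1-yl)phenyl}methyl)-6-ethyl-4-hydroxy-5-methyl-2H-pyran-2-one, via o-quinone methide 26 (not isolated)
Conditions: 6 (1.3 eq), 1,4-dioxane, 90 °C, N2 purge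
Reagents that add atoms: none
Why: The acidic pyrone protonates the benzylic amine, Me2NH is eliminated to the o-quinone methide, and intermolecular Michael addition of pyrone C3 (the only free nucleophilic carbon) re-aromatises the ring; no stereocentre is formed or disturbed.

## Compound list

1 | methyl 3-oxopentanoate | CCC(=O)CC(=O)OC | starting material
2 | N-methoxy-N-methylpropanamide | CCC(=O)N(C)OC | starting material
3 | sodium lithium dienolate (dianion) of methyl 3-oxopentanoate | CC=C([O-])C=C([O-])OC.[Na+].[Li+] | intermediate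
4 | sodium lithium salt of methyl 5-hydroxy-5-[methoxy(methyl)amino]-4-methyl-3-oxoheptanoate (alkoxide/enolate) | CCC([O-])(N(C)OC)C(C)C([O-])=CC(=O)OC.[Na+].[Li+] | intermediate
5 | methyl 4-methyl-3,5-dioxoheptanoate (racemic at C4, enolised) | CCC(=O)C(C)C(=O)CC(=O)OC | intermediate
6 | 6-ethyl-4-hydroxy-5-methyl-2H-pyran-2-one | CCc1oc(=O)cc(O)c1C | intermediate
7 | (R)-4-benzyloxazolidin-2-one | O=C1N[C@H](Cc2ccccc2)CO1 | starting material
8 | butanoyl chloride | CCCC(Cl)=O | starting material
9 | lithium salt (N-lithio) of (R)-4-benzyloxazolidin-2-one | [Li]N1[C@H](Cc2ccccc2)COC1=O | intermediate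
10 | (R)-4-benzyl-3-butanoyloxazolidin-2-one | CCCC(=O)N1[C@H](Cc2ccccc2)COC1=O | intermediate
11 | sodium (Z)-enolate of 10 | CC/C=C(\[O-])N1[C@H](Cc2ccccc2)COC1=O.[Na+] | intermediate
12 | (R)-4-benzyl-3-[(R)-2-methylbutanoyl]oxazolidin-2-one | CC[C@@H](C)C(=O)N1[C@H](Cc2ccccc2)COC1=O | intermediate
13 | lithium (R)-2-methylbutaneperoxoate | CC[C@@H](C)C(=O)O[O-].[Li+] | intermediate
14 | (R)-2-methylbutanoic acid | CC[C@@H](C)C(=O)O | intermediate
15 | (R)-1-(1H-imidazol-1-yl)-2-methylbutan-1-one | CC[C@@H](C)C(=O)n1ccnc1 | intermediate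
16 | (R)-N-methoxy-N,2-dimethylbutanamide | CC[C@@H](C)C(=O)N(C)OC | intermediate
17 | 5-methoxybenzene-1,3-diol (5-methoxyresorcinol) | COc1cc(O)cc(O)c1 | starting material
18 | 1-methoxy-3,5-bis(methoxymethoxy)benzene | COCOc1cc(OC)cc(OCOC)c1 | intermediate
19 | [4-methoxy-2,6-bis(methoxymethoxy)phenyl]lithium | [Li]c1c(OCOC)cc(OC)cc1OCOC | intermediate
20 | lithium (2R)-1-[methoxy(methyl)amino]-1-[4-methoxy-2,6-bis(methoxymethoxy)phenyl]-2-methylbutan-1-olate (carbinol centre undefined) | CC[C@@H](C)C(O[Li])(N(C)OC)c1c(OCOC)cc(OC)cc1OCOC | intermediate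
21 | (R)-1-[4-methoxy-2,6-bis(methoxymethoxy)phenyl]-2-methylbutan-1-one | CC[C@@H](C)C(=O)c1c(OCOC)cc(OC)cc1OCOC | intermediate
22 | (R)-1-(2,6-dihydroxy-4-methoxyphenyl)-2-methylbutan-1-one | CC[C@@H](C)C(=O)c1c(O)cc(OC)cc1O | intermediate
23 | 1-bromo-3-methylbut-2-ene (prenyl bromide) | CC(C)=CCBr | starting material
24 | (R)-1-[2,6-dihydroxy-4-methoxy-3-(3-methylbut-2-en-1-yl)phenyl]-2-methylbutan-1-one | CC[C@@H](C)C(=O)c1c(O)cc(OC)c(CC=C(C)C)c1O | intermediate
25 | (R)-1-{3-[(dimethylamino)methyl]-2,6-dihydroxy-4-methoxy-5-(3-methylbut-2-en-1-yl)phenyl}-2-methylbutan-1-one | CC[C@@H](C)C(=O)c1c(O)c(CN(C)C)c(OC)c(CC=C(C)C)c1O | intermediate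
26 | 3-hydroxy-5-methoxy-2-[(2R)-2-methylbutanoyl]-4-(3-methylbut-2-en-1-yl)-6-methylidenecyclohexa-2,4-dien-1-one (o-quinone methide) | CC[C@@H](C)C(=O)C1=C(O)C(CC=C(C)C)=C(OC)C(=C)C1=O | intermediate
27 | 3-({2,4-dihydroxy-6-methoxy-3-[(2R)-2-methylbutanoyl]-5-(3-methylbut-2-en-1-yl)phenyl}methyl)-6-ethyl-4-hydroxy-5-methyl-2H-pyran-2-one (CNP0279667.1) | CCc1oc(=O)c(Cc2c(O)c(C(=O)[C@H](C)CC)c(O)c(CC=C(C)C)c2OC)c(O)c1C | target

## Step count and risks

Total steps: 12. Longest linear sequence: 9 steps (3, 4, 5, 6, 8, 9, 10, 11, 12, counted from 7).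

Three steps most likely to fail:

**Step 8** (lithiation at the wrong ring position, or sluggish addition of the hindered aryllithium to the α-branched amide). The fallback sets out from 14 and comes back at 22, so steps 6–9 are not needed. Acid 14 is converted with oxalyl chloride and catalytic DMF (CH2Cl2, 0 °C) into (R)-2-methylbutanoyl chloride F1. F1 acylates phloroglucinol (benzene-1,3,5-triol, Oc1cc(O)cc(O)c1; AlCl3, PhNO2/CH2Cl2, 0 °C → rt, Friedel–Crafts) to give (R)-2-methyl-1-(2,4,6-trihydroxyphenyl)butan-1-one F2. Me2SO4 (1.0 eq) with K2CO3 in acetone then methylates the most acidic, non-chelated para-OH to give 22. The ee must be checked by chiral HPLC because the Lewis-acid step can erode it.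

**Step 10** (O-prenylation, bis-prenylation, modest conversion). The fallback sets out from 22 and comes back at 24. Mono-O-alkylation with 23 (K2CO3, acetone, rt; the second OH stays chelated) gives (R)-1-{2-hydroxy-4-methoxy-6-[(3-methylbut-2-en-1-yl)oxy]phenyl}-2-methylbutan-1-one F3. The prenyl group is then moved from O to C with montmorillonite K10 (CH2Cl2, 0 °C, [1,3]-shift) or by Eu(fod)3-catalysed Claisen–Cope rearrangement. Because the ring is symmetric, migration to either free ring carbon gives 24.

**Step 12** (o-quinone methide side reactions: oligomerisation, O-alkylation, double alkylation of the pyrone). The fallback sets out from 6 and 24 and comes back at 27, bypassing 25, with the roles of the partners reversed. Pyrone 6 with Eschenmoser's salt and Et3N (MeCN, rt) gives 3-[(dimethylamino)methyl]-6-ethyl-4-hydroxy-5-methyl-2H-pyran-2-one F4. On warming with 24 (MeCN, 60 °C) it loses dimethylamine to give 6-ethyl-5-methyl-3-methylidene-2H-pyran-2,4(3H)-dione F5, which is not isolated. This doubly activated Michael acceptor is attacked by the free ring carbon of 24 (Friedel–Crafts-type conjugate addition) to give 27.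

## Further compounds

F1 | step 8 | (R)-2-methylbutanoyl chloride | CC[C@@H](C)C(=O)Cl
F2 | step 8 | (R)-2-methyl-1-(2,4,6-trihydroxyphenyl)butan-1-one | CC[C@@H](C)C(=O)c1c(O)cc(O)cc1O
F3 | step 10 | (R)-1-{2-hydroxy-4-methoxy-6-[(3-methylbut-2-en-1-yl)oxy]phenyl}-2-methylbutan-1-one | CC[C@@H](C)C(=O)c1c(O)cc(OC)cc1OCC=C(C)C
F4 | step 12 | 3-[(dimethylamino)methyl]-6-ethyl-4-hydroxy-5-methyl-2H-pyran-2-one | CCc1oc(=O)c(CN(C)C)c(O)c1C
F5 | step 12 | 6-ethyl-5-methyl-3-methylidene-2H-pyran-2,4(3H)-dione | CCC1=C(C)C(=O)C(=C)C(=O)O1
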